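**Plan**

- Retrosynthesis: the C5–OOH bond is cut first (Schenck ene reaction on a 4-ene), then C5–C10 (transannular cation–olefin cyclisation of a germacra-1(10),4-diene), then C3–C4 of the ten-membered ring (Ni/Cr alkenyl–aldehyde closure), then C7–C8 (asymmetric chromium allylation); this leaves a C8–C3 aldehyde and a C13–C4 bromo iodide.
- Enabling feature: C5–C10 is the one bond shared by ring A (C1–C5, C10) and ring B (C5–C10), and it bisects the ten-carbon perimeter C1–C10. Both six-membered rings and the quaternary C10 can therefore come from one (1(10)E,4E)-cyclodecadiene.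
- Forward: the two fragments are joined at C7–C8, the ten-membered ring is closed at C3–C4, rings A and B arise together in one step, and oxygen is placed on C5 last.
- Stereochemistry: C7 and C8 come from a catalyst-controlled, syn-selective allylation; C3 (ring closure), C10 (transannular step) and C5 (α-face ene reaction) are relayed from them through the ring conformation.
- Remark: germacrane/eudesmane numbering (C1–C15) is used for all intermediates; in step 10 the ligand antipode is the one that sends the allyl group to the Si face of the aldehyde (8R).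

Key step: step 16

**Route**

Step 1
Reactants: 1 3-butyn-1-ol
Product: 2 tert-butyl(but-3-yn-1-yloxy)dimethylsilane
Conditions: TBSCl, imidazole, CH2Cl2, 0 °C to rt
Reagents that add atoms: tert-butyldimethylsilyl chloride, CC(C)(C)[Si](C)(C)Cl
Why: Imidazole-promoted silylation of the primary alcohol is routine and keeps O8 masked through the organoaluminium chemistry of step 2.

Step 2
Reactants: 2 tert-butyl(but-3-yn-1-yloxy)dimethylsilane; 3 oxirane
Product: 6 (3E)-6-{[tert-butyl(dimethyl)silyl]oxy}-4-methylhex-3-en-1-ol, via alkenyldimethylalane 4 (not isolated), via lithium alkenylalanate 5 (not isolated)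
Conditions: Me3Al, Cp2ZrCl2 (25 mol %), CH2Cl2, 0 °C to rt; volatiles removed; n-BuLi, hexane/THF, −78 °C; oxirane, −78 °C to rt
Reagents that add atoms: trimethylaluminium, C[Al](C)C
Why: Zirconium-catalysed Negishi carboalumination adds methyl and aluminium syn across the terminal alkyne (methyl to the internal carbon), and the derived alanate opens oxirane with retention of alkene geometry, which fixes the 1(10)E alkene and delivers C2 and C3.

Step 3
Reactants: 6 (3E)-6-{[tert-butyl(dimethyl)silyl]oxy}-4-methylhex-3-en-1-ol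
Product: 7 tert-butyl({(3E)-6-[(4-methoxybenzyl)oxy]-3-methylhex-3-en-1-yl}oxy)dimethylsilane
Conditions: NaH, PMBCl, Bu4NI (cat.), THF/DMF, 0 °C to rt
Reagents that add atoms: 4-methoxybenzyl chloride, COc1ccc(CCl)cc1
Why: Williamson etherification puts a PMB group on O3 that should survive every step up to its oxidative release in step 12.

Step 4
Reactants: 7 tert-butyl({(3E)-6-[(4-methoxybenzyl)oxy]-3-methylhex-3-en-1-yl}oxy)dimethylsilane
Product: 8 (3E)-6-[(4-methoxybenzyl)oxy]-3-methylhex-3-en-1-ol
Conditions: CSA (cat.), MeOH, 0 °C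
Reagents that add atoms: none
Why: Acid-catalysed methanolysis cleaves the primary TBS ether selectively while the PMB ether and the trisubstituted alkene are inert.

Step 5
Reactants: 8 (3E)-6-[(4-methoxybenzyl)oxy]-3-methylhex-3-en-1-ol
Product: 9 (3E)-6-[(4-methoxybenzyl)oxy]-3-methylhex-3-enal
Conditions: DMP, pyridine, CH2Cl2, 0 °C; used crude
Reagents that add atoms: none
Why: Buffered Dess–Martin oxidation gives the β,γ-unsaturated C8 aldehyde without acid or base strong enough to move the alkene into conjugation.

Step 6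
Reactants: 10 pent-3-yn-1-ol
Product: 12 (3E)-4-iodopent-3-en-1-ol, via alkenylzirconocene chloride 11 (not isolated)
Conditions: Cp2Zr(H)Cl (2.5 equiv), THF, rt to 45 °C; then I2, 0 °C
Reagents that add atoms: iodine, II
Why: Hydrozirconation with the Schwartz reagent is a syn addition that, with excess reagent and gentle warming, equilibrates zirconium to the less hindered methyl-bearing carbon, and iodinolysis with retention gives the E iodide that later becomes the 4E alkene.

Step 7
Reactants: 12 (3E)-4-iodopent-3-en-1-ol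
Product: 13 (3E)-4-iodopent-3-enal
Conditions: DMP, pyridine, CH2Cl2, 0 °C; solution used at once
Reagents that add atoms: none
Why: Buffered Dess–Martin oxidation is mild enough to give this isomerisation-prone β,γ-unsaturated aldehyde, which is not stored.

Step 8
Reactants: 13 (3E)-4-iodopent-3-enal; 14 methyl propiolate
Product: 16 methyl (5E)-3-hydroxy-6-iodo-2-methylidenehept-5-enoate (racemic), via methyl 2-(diisobutylalumanyl)acrylate 15 (not isolated)
Conditions: 14, i-Bu2AlH, NMO, THF, 0 °C; then 13, 0 °C to rt
Reagents that add atoms: none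
Why: Conjugate hydroalumination of the propiolate gives an α-aluminoacrylate that adds to the aldehyde (vinylalumination), which furnishes the Morita–Baylis–Hillman-type alcohol without the amine base that would isomerise the aldehyde; the carbinol centre is racemic and is erased in step 9.

Step 9
Reactants: 16 methyl (5E)-3-hydroxy-6-iodo-2-methylidenehept-5-enoate
Product: 17 methyl (2Z,5E)-2-(bromomethyl)-6-iodohepta-2,5-dienoate
Conditions: NBS, Me2S, CH2Cl2, 0 °C to rt
Reagents that add atoms: N-bromosuccinimide, O=C1CCC(=O)N1Br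
Why: Corey–Kim-type bromination of a Baylis–Hillman alcohol goes with allylic transposition and should give the thermodynamically preferred Z 2-(bromomethyl)enoate, in which C6 is cis to CH2Br.

Step 10
Reactants: 9 (3E)-6-[(4-methoxybenzyl)oxy]-3-methylhex-3-enal; 17 methyl (2Z,5E)-2-(bromomethyl)-6-iodohepta-2,5-dienoate
Product: 19 methyl (3R,4R,6E)-4-hydroxy-3-[(2E)-3-iodobut-2-en-1-yl]-9-[(4-methoxybenzyl)oxy]-6-methyl-2-methylidenenon-6-enoate, via trimethylsilyl ether 18 (not isolated)
Conditions: CrCl2 (10 mol %), chiral carbazole-bridged bis(oxazoline) ligand (12 mol %), Mn, TMSCl, i-Pr2NEt (cat.), THF, rt; then aq. citric acid, 0 °C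
Reagents that add atoms: none
Why: In this chromium-catalysed enantioselective Nozaki–Hiyama allylation the 2-(methoxycarbonyl)allylchromium reacts at its γ-carbon through a Zimmerman–Traxler chair with the aldehyde residue equatorial and the C6 arm axial (Z geometry), which gives the syn C7/C8 pair, while the ligand directs attack to the Si face of the aldehyde and so sets 7R,8R (nonenoate C3,C4); the alkenyl iodide does not react in the absence of nickel.

Step 11
Reactants: 19 methyl (3R,4R,6E)-4-hydroxy-3-[(2E)-3-iodobut-2-en-1-yl]-9-[(4-methoxybenzyl)oxy]-6-methyl-2-methylidenenon-6-enoate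
Product: 20 methyl (3R,4R,6E)-4-acetoxy-3-[(2E)-3-iodobut-2-en-1-yl]-9-[(4-methoxybenzyl)oxy]-6-methyl-2-methylidenenon-6-enoate
Conditions: Ac2O, pyridine, DMAP (cat.), CH2Cl2, 0 °C
Reagents that add atoms: acetic anhydride, CC(=O)OC(C)=O
Why: DMAP-catalysed acetylation is fast and is run directly on the crude hydroxy ester so that the syn 8-hydroxy group is capped before it can lactonise onto the methyl ester.

Step 12
Reactants: 20 methyl (3R,4R,6E)-4-acetoxy-3-[(2E)-3-iodobut-2-en-1-yl]-9-[(4-methoxybenzyl)oxy]-6-methyl-2-methylidenenon-6-enoate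
Product: 21 methyl (3R,4R,6E)-4-acetoxy-9-hydroxy-3-[(2E)-3-iodobut-2-en-1-yl]-6-methyl-2-methylidenenon-6-enoate
Conditions: DDQ, CH2Cl2/pH 7 buffer, 0 °C
Reagents that add atoms: none
Why: Oxidative PMB cleavage by DDQ runs under neutral conditions that should leave the acetate, the acrylate, the alkenyl iodide and the skipped dienes untouched.

Step 13
Reactants: 21 methyl (3R,4R,6E)-4-acetoxy-9-hydroxy-3-[(2E)-3-iodobut-2-en-1-yl]-6-methyl-2-methylidenenon-6-enoate
Product: 22 methyl (3R,4R,6E)-4-acetoxy-3-[(2E)-3-iodobut-2-en-1-yl]-6-methyl-2-methylidene-9-oxonon-6-enoate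
Conditions: DMP, pyridine, CH2Cl2, 0 °C; used crude
Reagents that add atoms: none
Why: Buffered Dess–Martin oxidation gives the β,γ-unsaturated C3 aldehyde without touching the other functional groups.

Step 14
Reactants: 22 methyl (3R,4R,6E)-4-acetoxy-3-[(2E)-3-iodobut-2-en-1-yl]-6-methyl-2-methylidene-9-oxonon-6-enoate
Product: 24 methyl (3S,7R,8R)-8-acetoxy-3-hydroxygermacra-1(10)E,4E,11(13)-trien-12-oate, via alkenylchromium dichloride 23 (not isolated)
Conditions: CrCl2 (8 equiv), NiCl2 (2 mol %), DMSO/THF, 0.003 M, slow addition, rt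
Reagents that add atoms: none
Why: In this intramolecular Nozaki–Hiyama–Kishi coupling the nickel-catalysed formation of the alkenylchromium keeps the E geometry and its addition to the aldehyde at high dilution closes the ten-membered ring at C3–C4, and the 3S carbinol should result from Re-face addition in a chair–chair-like transition state that holds the chromium-bound oxygen on the ring periphery and the C7 arm pseudo-equatorial.

Step 15
Reactants: 24 methyl (3S,7R,8R)-8-acetoxy-3-hydroxygermacra-1(10)E,4E,11(13)-trien-12-oate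
Product: 25 methyl (3S,7R,8R)-8-acetoxy-3-(isobutyryloxy)germacra-1(10)E,4E,11(13)-trien-12-oate
Conditions: (i-PrCO)2O, Et3N, DMAP (cat.), CH2Cl2, 0 °C to rt
Reagents that add atoms: isobutyric anhydride, CC(C)C(=O)OC(=O)C(C)C
Why: DMAP-catalysed acylation of the secondary allylic alcohol proceeds with retention at C3 under basic conditions that the acid-sensitive germacradiene tolerates.

Step 16
Reactants: 25 methyl (3S,7R,8R)-8-acetoxy-3-(isobutyryloxy)germacra-1(10)E,4E,11(13)-trien-12-oate
Product: 26 methyl (3S,7R,8R,10R)-8-acetoxy-3-(isobutyryloxy)eudesma-4,11(13)-dien-12-oate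
Conditions: TsOH·H2O (20 mol %), CH2Cl2, 0 °C to rt
Reagents that add atoms: none
Why: TsOH protonates C1 of the 1(10)-alkene (the 4,5-alkene is the less basic one because the adjacent 3-acyloxy group withdraws electron density), and the tertiary C10 cation is captured across the ring by C5 of the 4,5-alkene, which forms the C5–C10 bond and leaves a tertiary C4 cation that loses H5 to give the tetrasubstituted 4-ene. This is the acid-induced transannular cyclisation of germacra-1(10),4-dienes to eudesmanes, a cation–olefin cyclisation known for germacrene-type hydrocarbons, alcohols and lactones. The one new bond closes both rings at once: ring A (C1–C5, C10) in a 6-endo-trig mode, since C4 stays inside it, and ring B (C5–C10) in a 6-exo-trig mode, since C4 lies outside it. The only new stereocentre, C10, is fixed by the chair–chair-like conformer of the ten-membered ring in which the C3 ester and the C7 acrylate arm are pseudo-equatorial and both methyl groups point to the β face, so that C5 adds to the face of C10 that leaves C14 cis to the C7 arm (10R), while C3, C7 and C8 are not touched. The step needs regioselective proton loss from C5: loss of H3 would give an enol ester and is disfavoured by the acyloxy group, and the exocyclic 4(15)-isomer formed by loss from C15 should re-enter the same C4 cation under the acid and drain to the more substituted alkene. Low temperature and short contact time are chosen so that the allylic isobutyrate does not ionise.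

Step 17
Reactants: 26 methyl (3S,7R,8R,10R)-8-acetoxy-3-(isobutyryloxy)eudesma-4,11(13)-dien-12-oate
Product: 27 methyl (3S,5S,7R,8R,10R)-8-acetoxy-5-hydroperoxy-3-(isobutyryloxy)eudesma-4(15),11(13)-dien-12-oate (CNP0244758.1)
Conditions: O2, methylene blue (cat.), hν (visible), CH2Cl2, −20 °C
Reagents that add atoms: dioxygen, O=O
Why: In the Schenck ene reaction singlet oxygen should attack the electron-rich tetrasubstituted 4-ene from the α face, opposite the angular C14 methyl, bond to C5 (the carbon remote from the electron-withdrawing 3-acyloxy group) and take a hydrogen from C15, which gives the 5α-hydroperoxide (5S) and the 4(15)-alkene, while the electron-poor acrylate alkene does not react.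

**Compound list**

1 | 3-butyn-1-ol | C#CCCO | starting material
2 | tert-butyl(but-3-yn-1-yloxy)dimethylsilane | C#CCCO[Si](C)(C)C(C)(C)C | intermediate
3 | oxirane | C1CO1 | starting material
4 | [(1E)-4-{[tert-butyl(dimethyl)silyl]oxy}-2-methylbut-1-en-1-yl]dimethylalane | C[Al](C)/C=C(\C)CCO[Si](C)(C)C(C)(C)C | intermediate
5 | lithium butyl[(1E)-4-{[tert-butyl(dimethyl)silyl]oxy}-2-methylbut-1-en-1-yl]dimethylalanate | [Li+].CCCC[Al-](C)(C)/C=C(\C)CCO[Si](C)(C)C(C)(C)C | intermediate
6 | (3E)-6-{[tert-butyl(dimethyl)silyl]oxy}-4-methylhex-3-en-1-ol | OCC/C=C(\C)CCO[Si](C)(C)C(C)(C)C | intermediate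
7 | tert-butyl({(3E)-6-[(4-methoxybenzyl)oxy]-3-methylhex-3-en-1-yl}oxy)dimethylsilane | COc1ccc(COCC/C=C(\C)CCO[Si](C)(C)C(C)(C)C)cc1 | intermediate
8 | (3E)-6-[(4-methoxybenzyl)oxy]-3-methylhex-3-en-1-ol | COc1ccc(COCC/C=C(\C)CCO)cc1 | intermediate
9 | (3E)-6-[(4-methoxybenzyl)oxy]-3-methylhex-3-enal | COc1ccc(COCC/C=C(\C)CC=O)cc1 | intermediate
10 | pent-3-yn-1-ol | CC#CCCO | starting material
11 | O-zirconated (E)-alkenylzirconocene chloride from 10 | C/C(=C\CCO[Zr](Cl)(C1C=CC=C1)C1C=CC=C1)[Zr](Cl)(C1C=CC=C1)C1C=CC=C1 | intermediate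
12 | (3E)-4-iodopent-3-en-1-ol | C/C(I)=C\CCO | intermediate
13 | (3E)-4-iodopent-3-enal | C/C(I)=C\CC=O | intermediate
14 | methyl propiolate | C#CC(=O)OC | starting material
15 | methyl 2-(diisobutylalumanyl)acrylate | C=C(C(=O)OC)[Al](CC(C)C)CC(C)C | intermediate
16 | methyl (5E)-3-hydroxy-6-iodo-2-methylidenehept-5-enoate (racemic) | C=C(C(=O)OC)C(O)C/C=C(\C)I | intermediate
17 | methyl (2Z,5E)-2-(bromomethyl)-6-iodohepta-2,5-dienoate | COC(=O)/C(CBr)=C/C/C=C(\C)I | intermediate
18 | trimethylsilyl ether of 19 | C=C(C(=O)OC)[C@@H](C/C=C(\C)I)[C@H](O[Si](C)(C)C)C/C(C)=C/CCOCc1ccc(OC)cc1 | intermediate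
19 | methyl (3R,4R,6E)-4-hydroxy-3-[(2E)-3-iodobut-2-en-1-yl]-9-[(4-methoxybenzyl)oxy]-6-methyl-2-methylidenenon-6-enoate | C=C(C(=O)OC)[C@@H](C/C=C(\C)I)[C@H](O)C/C(C)=C/CCOCc1ccc(OC)cc1 | intermediate
20 | methyl (3R,4R,6E)-4-acetoxy-3-[(2E)-3-iodobut-2-en-1-yl]-9-[(4-methoxybenzyl)oxy]-6-methyl-2-methylidenenon-6-enoate | C=C(C(=O)OC)[C@@H](C/C=C(\C)I)[C@H](OC(C)=O)C/C(C)=C/CCOCc1ccc(OC)cc1 | intermediate
21 | methyl (3R,4R,6E)-4-acetoxy-9-hydroxy-3-[(2E)-3-iodobut-2-en-1-yl]-6-methyl-2-methylidenenon-6-enoate | C=C(C(=O)OC)[C@@H](C/C=C(\C)I)[C@H](OC(C)=O)C/C(C)=C/CCO | intermediate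
22 | methyl (3R,4R,6E)-4-acetoxy-3-[(2E)-3-iodobut-2-en-1-yl]-6-methyl-2-methylidene-9-oxonon-6-enoate | C=C(C(=O)OC)[C@@H](C/C=C(\C)I)[C@H](OC(C)=O)C/C(C)=C/CC=O | intermediate
23 | alkenylchromium dichloride from 22 | C=C(C(=O)OC)[C@@H](C/C=C(\C)[Cr](Cl)Cl)[C@H](OC(C)=O)C/C(C)=C/CC=O | intermediate
24 | methyl (3S,7R,8R)-8-acetoxy-3-hydroxygermacra-1(10)E,4E,11(13)-trien-12-oate | C=C(C(=O)OC)[C@H]1C/C=C(C)/[C@@H](O)C/C=C(C)/C[C@H]1OC(C)=O | intermediate
25 | methyl (3S,7R,8R)-8-acetoxy-3-(isobutyryloxy)germacra-1(10)E,4E,11(13)-trien-12-oate | C=C(C(=O)OC)[C@H]1C/C=C(C)/[C@@H](OC(=O)C(C)C)C/C=C(C)/C[C@H]1OC(C)=O | intermediate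
26 | methyl (3S,7R,8R,10R)-8-acetoxy-3-(isobutyryloxy)eudesma-4,11(13)-dien-12-oate | C=C(C(=O)OC)[C@H]1CC2=C(C)[C@@H](OC(=O)C(C)C)CC[C@]2(C)C[C@H]1OC(C)=O | intermediate
27 | methyl (3S,5S,7R,8R,10R)-8-acetoxy-5-hydroperoxy-3-(isobutyryloxy)eudesma-4(15),11(13)-dien-12-oate | C=C(C(=O)OC)[C@H]1C[C@@]2(OO)C(=C)[C@@H](OC(=O)C(C)C)CC[C@]2(C)C[C@H]1OC(C)=O | target

**Step count**

Total: 17 steps. Longest linear sequence: 13 steps (steps 1–5, then 10–17); steps 6–9 form the second branch.

**Steps most likely to fail**

Step 14. The chromium-bound aldehyde may be attacked on its Si face, because the bias from C7 and C8 reaches C3 only through the conformation of the closing ring; the C3 epimer would then dominate. The fallback sets out from 22 and returns at 25. The ring closure is run as described, and if it delivers mainly methyl 8β-acetoxy-3α-hydroxygermacra-1(10)E,4E,11(13)-trien-12-oate F1, this alcohol is not acylated with retention. It is instead esterified with isobutyric acid under Mitsunobu conditions (PPh3, DIAD, toluene, 0 °C), which inverts C3 and should give 25 directly.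

Step 16. The C4 cation may lose a proton from C15 instead of C5, and the adjacent isobutyrate slows re-protonation of the exocyclic alkene, so the mixture may not drain to the 4-ene. The fallback sets out from 25 and returns at 26. The cyclisation is stopped at the kinetic mixture and the exocyclic isomer, methyl 8β-acetoxy-3β-(isobutyryloxy)-5αH-eudesma-4(15),11(13)-dien-12-oate F2, is separated. Its double bond is then moved into the ring in a separate, non-cationic operation with PdCl2(MeCN)2 (cat.) in CH2Cl2 (π-allyl/hydride shift), which should end at the tetrasubstituted alkene 26.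

Step 17. Singlet oxygen may bond to C4 and take a hydrogen from C6, or take H3, so that regioisomeric hydroperoxides form beside the wanted one. The fallback sets out from 26 and returns at 27, and it builds the C5–O bond and the exocyclic alkene in separate operations. Epoxidation with mCPBA from the α face would give methyl 8β-acetoxy-4α,5α-epoxy-3β-(isobutyryloxy)eudesm-11(13)-en-12-oate F3. Isomerisation of the epoxide with diethylaluminium 2,2,6,6-tetramethylpiperidide (toluene, 0 °C), which removes a C15 proton, would give the tertiary allylic alcohol methyl 8β-acetoxy-5α-hydroxy-3β-(isobutyryloxy)eudesma-4(15),11(13)-dien-12-oate F4. Acid-catalysed perhydrolysis (50 % H2O2, cat. H2SO4, Et2O, 0 °C) would then exchange OH for OOH through the tertiary allyl cation, with axial capture on the α face expected, to give 27.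

Further compounds
F1 | step 14 | methyl 8β-acetoxy-3α-hydroxygermacra-1(10)E,4E,11(13)-trien-12-oate | C=C(C(=O)OC)[C@H]1C/C=C(C)/[C@H](O)C/C=C(C)/C[C@H]1OC(C)=O
F2 | step 16 | methyl 8β-acetoxy-3β-(isobutyryloxy)-5αH-eudesma-4(15),11(13)-dien-12-oate | C=C(C(=O)OC)[C@H]1C[C@H]2C(=C)[C@@H](OC(=O)C(C)C)CC[C@]2(C)C[C@H]1OC(C)=O
F3 | step 17 | methyl 8β-acetoxy-4α,5α-epoxy-3β-(isobutyryloxy)eudesm-11(13)-en-12-oate | C=C(C(=O)OC)[C@H]1C[C@@]23O[C@]2(C)[C@@H](OC(=O)C(C)C)CC[C@]3(C)C[C@H]1OC(C)=O
F4 | step 17 | methyl 8β-acetoxy-5α-hydroxy-3β-(isobutyryloxy)eudesma-4(15),11(13)-dien-12-oate | C=C(C(=O)OC)[C@H]1C[C@@]2(O)C(=C)[C@@H](OC(=O)C(C)C)CC[C@]2(C)C[C@H]1OC(C)=O
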